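## Structural features

Epoxypholamin A is a trans-fused drim-7-ene decalin (ring A = C1–C5/C10, ring B = C5–C10; C7=C8 with the C12 methyl on C8; 4α-CH2OH (C13), 4β-CH3, 10β-CH3, 5α-H, 9α-H) whose C9 carries, through the single methylene C11, a six-membered epoxyquinol ring C1'–C6'. In that ring C1' (quaternary, bonded to C11) and C2' share an oxirane, C3' is a ketone conjugated to C4'=C5', C4' bears a hydroxymethyl group (C7') and C6' is a secondary carbinol. The decalin stereocentres C4, C5, C10 and C9 are contiguous and are those of the abietane resin acids. The quinol stereocentres C6', C1' and C2' are also contiguous, with the C6' hydroxyl trans to the oxirane oxygen (1'S,2'S,6'R). The two arrays are insulated by C11: C9 is two bonds from C1' and cannot be relied on to bias the quinol ring. The epoxy enone is sensitive to base and nucleophiles, the tertiary C1'–O bond next to an allylic carbinol is sensitive to acid, and C7=C8 can migrate or be attacked by electrophilic oxidants. The real difficulty is absolute control at C1'/C2' on a nearly flat ring, on one of two enone double bonds, independently of the decalin. The feature exploited is that C3' and C6' are para-related oxygenated carbons, so the ring is a masked 2,5-disubstituted hydroquinone: with C6' as ketone and C3' as spiro ketal of a C2-symmetric diol, C1'=C2' is the only enone bond with a free β carbon (C2'), and C2' lies next to the ketal whose phenyl groups distinguish its two faces.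

## Logic of the disconnections

**26 ⇒ 25 ⇒ 24.** The O–H bonds at C13 and C7' are traced to O–Si bonds (25) and the C3' carbonyl to the two C3'–O bonds of a dioxolane (24). The free epoxy enone is the most fragile array and should appear last. The gain is that every hydroxyl except C6'–OH is masked and C3' is held at the quinone oxidation level without being an electrophile. The forward steps must cleave a robust diphenyl dioxolane and two primary silyl ethers without opening the C1'–C2' oxirane.

**24 ⇒ 23.** The C6'–H bond is cut. A C6' ketone is what makes C1'=C2' an enone, so the carbinol is best introduced after the epoxide. The gain is one stereocentre fewer. The demand is 1,2-delivery of hydride from the oxirane face.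

**23 ⇒ 21.** The C1'–O and C2'–O bonds are cut. This removes the oxirane ring and two stereocentres and returns a planar dienone whose only stereochemical information is the ketal on C3'. The forward step must choose C1'=C2' over C4'=C5' and one face of C2' over the other.

**21 ⇒ 19 + 20, then 19 ⇒ 17 (through 18).** The dioxolane C3'–O bonds are exchanged for two C3'–OMe bonds, and then one C3'–OMe bond and the C6' carbonyl are traced to a 4-methoxyphenol. An arene fixes which carbon becomes ketal (the one bearing OMe) and which becomes ketone (the one bearing OH). The demand is that the C6' oxygen is a free phenol and the C3' oxygen a methyl ether at that point. A late monomethylation of a hydroquinone would leave this choice to chance, so the two oxygens are differentiated from the first step of the arene synthesis.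

**17 ⇒ 16 ⇒ 15.** The C8–C12 bond is cut, with C7=C8 traced to an enol triflate of a C8 ketone. This places the double bond unambiguously, whereas dehydration of a C8 carbinol would give positional isomers. The gain is that the C8 ketone is exactly what ring cleavage of the terpene delivers. The demand is kinetic enolisation toward C7 and not C9.

**15 ⇒ 6 + 12 (through 13 and 14).** The C11–C1' bond, the only bond between the halves, is cut to a carboxylic acid derivative (one carbon longer, lost as CO2) and an aryl bromide. The position of bromine defines the attachment site, which avoids the regiochemical mixture expected from adding a C11 radical to a monosubstituted quinone. The coupling is placed at the C8-ketone stage so that the C11 radical has no C7=C8 bond three atoms away; a 1,2-vinyl shift is much faster than the corresponding acyl shift. The demand is that capture of a β-branched primary radical outruns its rearrangement.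

**6 ⇒ 5 ⇒ 4 ⇒ 3 ⇒ 2 ⇒ 1.** The C8 carbonyl and the chain-terminal carbonyl are reconnected to the two double bonds of a homoannular diene. 1 already holds C4 (with the oxidised 4α carbon), C5, C9 and C10 in the required configuration, and double cleavage of its ring-C diene leaves C8 as ketone and a two-carbon chain on C9. All four decalin stereocentres therefore come from the chiral pool. The demand is exhaustive ozonolysis without loss of the C9 configuration.

**12 ⇒ 11 ⇒ 10 ⇒ 9 ⇒ 8 ⇒ 7.** The C–Br, O–Si, O–CH3 and O–acyl bonds are cut. In 7 the aldehyde differentiates the chelated 2-hydroxyl from the free 5-hydroxyl, and the free phenol later directs bromine to the carbon that becomes C1'. The demands are selective monoacylation and ortho-selective bromination.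

## Other disconnections considered

**Alternative 1:** The cut is at C3'–O and C6'–O: both oxygens are traced to one molecule of O2 added across the cyclohexa-1,3-diene A1 (C6'=C1'–C2'=C3', sp3 C4' bearing CH2OTBS). The forward key step is sensitised photo-oxygenation, a suprafacial [4+2] addition giving endoperoxide A2 with the bridge anti to the C4' substituent. It would be followed by Kornblum–DeLaMare opening to hydroxy enone A3, nucleophilic epoxidation of C1'=C2', dehydrogenation across C4'–C5' (which erases C4') and desilylation.
- In favour: the step needs no auxiliary and only O2 and light. C6' arrives directly at the carbinol level with its configuration tied to C4'; on this point it is better than the chosen plan, which needs a separate stereoselective ketone reduction. The pericyclic mechanism guarantees the cis relation of the two new C–O bonds.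
- Against: the absolute problem is only moved to C4' of A1, a centre as remote from the decalin as C1', in a diene prone to aromatisation and 1,5-hydrogen shifts. Singlet oxygen can also react with the trisubstituted C7=C8 bond in an ene reaction. The Kornblum–DeLaMare step must remove C3'–H and not C6'–H. The oxirane must still be set trans to the C6' hydroxyl on A3 with no controller next to C2'.
- Comparison: on structure it is equal or better at C6' and weaker at C1'/C2'. On mechanism the cycloaddition is more predictable than an auxiliary model, but three later selectivities are open. On step economy it needs four or five steps after its key step against three here, plus an asymmetric synthesis of A1.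

**Alternative 2:** The cut is at C4'=C5'. The forward key step is ring-closing metathesis of the acyclic epoxy dienone A4 with the second-generation Grubbs catalyst RuCl2(=CHPh)(PCy3)(H2IMes), giving the tris-silyl ether A5; desilylation then gives 26.
- In favour: all three quinol stereocentres would be set in open-chain chemistry by reagent control (for example asymmetric epoxidation of an allylic alcohol), a better-understood source of absolute configuration than a remote ketal; on this point it is better. Only one step follows the key step, also better than three.
- Against: A4 is hard to reach. Its quaternary C1' must carry C11, the oxirane and both arms, which calls for a junction at the hindered C11. Its α-methylene ketone arm is a polymerisable Michael acceptor and a slow metathesis partner, and ruthenium hydrides could move C7=C8.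
- Comparison: mechanistic reliability of the key step is about equal. Structurally the stereochemistry is more secure but the intermediates are more fragile. The end game is shorter, but the overall route is expected to be longer because no cheap arene supplies the six ring carbons.

**Alternative 3:** The cut is at C2'–C3', C1'–C6' and C5'–C6'. The forward key step is benzannulation of the terminal alkyne A6 with the Fischer carbene complex A7 of zerovalent chromium and one carbonyl ligand, giving phenol A8. A8 is the same compound as 18, so this is another way to assemble the arene (replacing steps 4–14); the same dearomatisation and epoxidation would follow.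
- Correction: for the silyloxymethyl group to end on C4', the alkenyl group of A7 must carry it on the carbon bonded to the carbene carbon (3-silyloxyprop-1-en-2-yl). A 2-substituted vinyl group would place it on C5'.
- In favour: regiochemistry follows from the alkyne (larger substituent next to the new phenol), and the two oxygens are differentiated automatically (OMe from the carbene, OH from the carbonyl ligand); this equals the chosen plan and needs no phenol protecting group. The aldehyde carbon of 4 would be kept as C1', so no carbon is discarded and no C11 radical is formed; on atom economy and rearrangement risk it is better.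
- Against: it uses a stoichiometric, air-sensitive chromium complex that needs its own preparation from Cr(CO)6. A6 requires the C8 methyl and C7=C8 to be installed while the aldehyde is masked. The electron-rich product must be freed from chromium without oxidation to the quinone, which would erase the oxygen differentiation.
- Comparison: the structural outcome is identical. The mechanism is a multistep organometallic cascade against a single cross-coupling. The step count is roughly equal; the chosen plan is preferred for scalability and reagents.

Key step: step 16

Assumption: the facial sense of step 16 is taken from a steric model of the (R,R)-dioxolane (worked out by hand, not verified). In that model the phenyl-bearing carbon leaning toward C2' lies on the face opposite to the one that must be oxygenated. If the opposite sense were found, the ketal of (S,S)-hydrobenzoin would be used in step 15 with nothing else changed.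

## Route

Step 1
Reactants: 1 levopimaric acid
Product: 2 levopimarol (abieta-8(14),12-dien-18-ol)
Conditions: LiAlH4, THF, 0 → 25 °C; aq. NaOH work-up
Reagents that add atoms: none
Why: Hydride reduction of the hindered 4α-carboxylic acid to the primary alcohol; the unactivated cisoid diene is inert to LiAlH4 and the basic work-up avoids its acid-catalysed isomerisation, so C4, C5, C9 and C10 are carried over from 1 untouched.

Step 2
Reactants: 2 levopimarol
Product: 3 18-(tert-butyldimethylsilyloxy)abieta-8(14),12-diene
Conditions: TBSCl, imidazole, DMF, 25 °C
Reagents that add atoms: tert-butyldimethylsilyl chloride, CC(C)(C)[Si](C)(C)Cl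
Why: Imidazole-promoted silylation of a primary neopentyl-type alcohol; this silyl ether is kept to the last step and tolerates ozone, chlorite, organozinc, amide base and mild acid.

Step 3
Reactants: 3 silyl ether of levopimarol
Product: 4 keto aldehyde (trans-decalin; C8 ketone; 9β-CH2CHO; 4α-CH2OTBS; 4β-Me; 10β-Me; 5α-H; 9α-H)
Conditions: O3, CH2Cl2, −78 °C; then PPh3, −78 → 25 °C
Reagents that add atoms: ozone, [O-][O+]=O
Why: Criegee ozonolysis of both trisubstituted bonds of the homoannular diene (C8=C14 and C12=C13, abietane numbering) leaves C8 as the ring-B ketone and the former C12 as the aldehyde at the end of the C9 side chain, while C13, C14 and the isopropyl group leave as a ketoaldehyde. C9 is α to the new ketone but already holds the equatorial, thermodynamically preferred side chain.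

Step 4
Reactants: 4 keto aldehyde
Product: 5 keto acid (9β-CH2CO2H; otherwise as 4)
Conditions: NaClO2, NaH2PO4, 2-methyl-2-butene, t-BuOH/H2O, 0 → 25 °C
Reagents that add atoms: sodium chlorite, [Na+].[O-]Cl=O
Why: Pinnick oxidation converts the aldehyde into the acid chemoselectively; the ketone, the silyl ether and the epimerisable C9 are unaffected in the phosphate buffer.

Step 5
Reactants: 5 keto acid
Product: 6 N-(acyloxy)phthalimide (redox-active ester) of 5
Conditions: N-hydroxyphthalimide, N,N'-diisopropylcarbodiimide, DMAP (cat.), CH2Cl2, 25 °C
Reagents that add atoms: N-hydroxyphthalimide, O=C1c2ccccc2C(=O)N1O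
Why: Carbodiimide (Steglich-type) acylation of N-hydroxyphthalimide gives the redox-active ester that serves as precursor of the C11 radical; nothing else in 5 is acylated.

Step 6
Reactants: 7 2,5-dihydroxybenzaldehyde
Product: 8 3-formyl-4-hydroxyphenyl pivalate
Conditions: t-BuCOCl (1.05 equiv), pyridine, CH2Cl2, −20 → 0 °C
Reagents that add atoms: pivaloyl chloride, CC(C)(C)C(=O)Cl
Why: The 2-hydroxyl is held in a hydrogen bond to the aldehyde and is the poorer nucleophile, so one equivalent of acyl chloride esterifies only the 5-hydroxyl. This fixes at the outset which oxygen becomes the C6' phenol and which the C3' methyl ether.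

Step 7
Reactants: 8 3-formyl-4-hydroxyphenyl pivalate
Product: 9 3-formyl-4-methoxyphenyl pivalate
Conditions: MeI, K2CO3, acetone, 50 °C
Reagents that add atoms: iodomethane, CI
Why: Williamson methylation of the remaining chelated phenol; the hindered aryl pivalate tolerates K2CO3 in dry acetone.

Step 8
Reactants: 9 3-formyl-4-methoxyphenyl pivalate
Product: 10 3-(hydroxymethyl)-4-methoxyphenol
Conditions: LiAlH4, THF, 0 °C; aq. NH4Cl
Reagents that add atoms: none
Why: LiAlH4 reduces the aldehyde to the benzylic alcohol (C7') and cleaves the aryl ester in the same operation, releasing the phenol that becomes the C6' oxygen.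

Step 9
Reactants: 10 3-(hydroxymethyl)-4-methoxyphenol
Product: 11 2-bromo-5-(hydroxymethyl)-4-methoxyphenol
Conditions: N-bromosuccinimide, MeCN, −20 → 0 °C, dark
Reagents that add atoms: N-bromosuccinimide, O=C1CCC(=O)N1Br
Why: Electrophilic aromatic bromination is governed by the free phenol: its para position carries OMe and the ortho position between OH and CH2OH is crowded, so bromine should enter the other ortho carbon, para to the hydroxymethyl group. This carbon becomes C1', which fixes the regiochemistry of the later C–C bond.

Step 10
Reactants: 11 2-bromo-5-(hydroxymethyl)-4-methoxyphenol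
Product: 12 bis-TBS ether of 11 (aryl O-TBS and benzylic O-TBS)
Conditions: TBSCl (2.5 equiv), imidazole, DMF, 25 °C
Reagents that add atoms: tert-butyldimethylsilyl chloride, CC(C)(C)[Si](C)(C)Cl
Why: Double silylation; the aryl silyl ether is a temporary mask that carbonate in methanol can later remove in the presence of the alkyl silyl ethers, and the benzylic silyl ether stays to the end.

Step 11
Reactants: 6 redox-active ester; 12 aryl bromide
Product: 15 aryl ketone (C11–C1' bond formed; C8 ketone; aryl O-TBS; C3'-OMe; two alkyl O-TBS), via arylmagnesium bromide 13 (not isolated), via arylzinc chloride 14 (not isolated)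
Conditions: 12 (3 equiv), Mg, LiCl, THF, 25 °C; ZnCl2, 0 °C; then 6, NiCl2(MeOCH2CH2OMe) (20 mol %), 4,4'-di-tert-butyl-2,2'-bipyridine (40 mol %), THF/DMF, 25 °C
Reagents that add atoms: none
Why: Nickel-catalysed decarboxylative Negishi-type arylation of an N-(acyloxy)phthalimide: single-electron reduction of 6 releases CO2 and the primary C11 radical, which is captured by the arylnickel species formed from 14 and gives the C11–C1' bond by reductive elimination. The coupling is run at the C8-ketone stage so that the radical has no C7=C8 bond available for a fast 1,2-vinyl shift; ketone and silyl ethers are inert to the arylzinc, and C9 is not touched.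

Step 12
Reactants: 15 aryl ketone
Product: 16 C7-enol triflate (C7=C8–OSO2CF3)
Conditions: KN(SiMe3)2, THF, −78 °C; PhNTf2, −78 → 0 °C
Reagents that add atoms: N-phenylbis(trifluoromethanesulfonimide), O=S(=O)(N(c1ccccc1)S(=O)(=O)C(F)(F)F)C(F)(F)F
Why: Kinetic deprotonation of the C8 ketone by the bulky amide occurs at the unhindered C7 methylene and not at the tertiary C9–H; O-triflation of the enolate fixes the double bond at C7=C8.

Step 13
Reactants: 16 enol triflate
Product: 17 drim-7-ene arene (C12 methyl on C8; aryl O-TBS; C3'-OMe; two alkyl O-TBS)
Conditions: MeZnCl, Pd(PPh3)4 (5 mol %), THF, 50 °C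
Reagents that add atoms: methylzinc chloride, C[Zn]Cl
Why: Negishi coupling of the enol triflate with methylzinc under zerovalent palladium installs the C12 methyl on C8 and completes the drim-7-ene unit without the positional isomers that dehydration of a carbinol would give.

Step 14
Reactants: 17 drim-7-ene arene
Product: 19 quinone dimethyl monoketal (C3'(OMe)2; C6' ketone), via free phenol 18 (not isolated)
Conditions: K2CO3 (0.5 equiv), MeOH/THF, 25 °C; then PhI(OAc)2, 0 °C
Reagents that add atoms: methanol, CO
Why: Catalytic methoxide cleaves the aryl silyl ether selectively (alkyl silyl ethers are stable), and the liberated 4-methoxyphenol 18 is oxidised at once by the trivalent-iodine reagent. Methanol traps the oxidised ring at the para carbon C3', so C3' becomes the dimethyl ketal and C6' the dienone carbonyl (oxidative dearomatisation of a p-alkoxyphenol).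

Step 15
Reactants: 19 quinone dimethyl monoketal; 20 (R,R)-hydrobenzoin
Product: 21 quinone monoketal with the (R,R)-hydrobenzoin ketal on C3' and the C6' ketone
Conditions: 20 (2 equiv), pyridinium p-toluenesulfonate (cat.), benzene, 50 °C, 5 Å molecular sieves
Reagents that add atoms: (R,R)-hydrobenzoin (20), O[C@H](c1ccccc1)[C@H](O)c1ccccc1
Why: Acid-catalysed transketalisation, driven by sequestration of methanol, replaces the two methoxy groups on C3' by the diol; because the diol is C2-symmetric, C3' does not become a stereocentre and one compound results. The non-aqueous, weakly acidic medium spares the silyl ethers and avoids hydrolysis to the quinone.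

Step 16
Reactants: 21 hydrobenzoin quinone monoketal
Product: 23 C1',C2'-epoxy quinone monoketal, via peroxy enolate 22 (not isolated)
Conditions: t-BuOOH (anhydrous, in decane), DBU, CH2Cl2, 0 → 25 °C
Reagents that add atoms: tert-butyl hydroperoxide, CC(C)(C)OO
Why: Weitz–Scheffer nucleophilic epoxidation: the tert-butyl peroxide anion adds in conjugate fashion to C2', the only unsubstituted β carbon of the C6' dienone, giving enolate 22, whose C1' then attacks the proximal peroxide oxygen and expels tert-butoxide. The closest known reaction type is the base/hydroperoxide epoxidation of quinone monoketals that carry the ketal of a C2-symmetric diol. The oxirane closes by a 3-exo-tet displacement at oxygen and must be cis-fused, so C1' takes its configuration from C2'. C2' is controlled by the dioxolane on the neighbouring C3': in the (R,R)-ketal the CHPh carbon on one ring face leans toward C2' and the one on the other face toward C4', so the peroxide is expected to enter C2' anti to the nearer phenyl, which gives the configuration required for 26. Site selectivity is needed against the C4'=C5' arm and against C7=C8: the former has a fully substituted β carbon (C4', bearing CH2OTBS and flanked by the ketal) and the latter is not electrophilic. Face selectivity is the open variable and cannot come from the decalin, which is insulated by C11. Silyl ethers and ketal are stable to the non-aqueous basic medium.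

Step 17
Reactants: 23 epoxy quinone monoketal
Product: 24 trans-epoxy carbinol (C6'–OH trans to the oxirane oxygen; C3' ketal retained)
Conditions: NaBH4, CeCl3·7H2O, MeOH/THF, −78 °C
Reagents that add atoms: none
Why: Luche reduction gives 1,2-reduction of the cross-conjugated ketone. Hydride is expected to enter C6' from the face of the oxirane oxygen, because the opposite face is screened by the C11 methylene and the decalin on the quaternary C1' and because cyclic α,β-epoxy ketones generally give trans epoxy alcohols under these conditions; this sets C6' trans to the epoxide.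

Step 18
Reactants: 24 trans-epoxy carbinol ketal
Product: 25 bis-TBS ether of epoxypholamin A (C3' enone unveiled)
Conditions: montmorillonite K-10 (acid-activated aluminosilicate clay, idealised Al2Si4O10(OH)2·nH2O), wet CH2Cl2, 25 °C
Reagents that add atoms: water, O
Why: Acid-catalysed hydrolysis of the now allylic C3' ketal (the oxocarbenium ion is stabilised by C4'=C5') unveils the enone. A solid acid in a non-polar solvent exposes the oxirane and the silyl ethers to acid only at the surface, and the diol 20 can be recovered.

Step 19
Reactants: 25 bis-TBS ether
Product: 26 epoxypholamin A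
Conditions: Et3N·3HF, MeCN/THF, 25 °C
Reagents that add atoms: none
Why: Fluoride-mediated cleavage of the two primary silyl ethers under nearly neutral conditions; the amine–HF complex is neither basic enough to attack the epoxy enone nor acidic enough to open the oxirane, and should give 26.

## Compound list

1 | levopimaric acid (abieta-8(14),12-dien-18-oic acid) | CC(C)C1=CC[C@H]2C(=C1)CC[C@H]1[C@](C)(C(=O)O)CCC[C@@]12C | starting material
2 | levopimarol (abieta-8(14),12-dien-18-ol) | CC(C)C1=CC[C@H]2C(=C1)CC[C@H]1[C@](C)(CO)CCC[C@@]12C | intermediate
3 | 18-(tert-butyldimethylsilyloxy)abieta-8(14),12-diene | CC(C)C1=CC[C@H]2C(=C1)CC[C@H]1[C@](C)(CO[Si](C)(C)C(C)(C)C)CCC[C@@]12C | intermediate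
4 | keto aldehyde: trans-decalin with C8 ketone, 9β-CH2CHO, 4α-CH2OTBS, 4β-Me, 10β-Me, 5α-H, 9α-H | O=C1CC[C@H]2[C@](C)(CO[Si](C)(C)C(C)(C)C)CCC[C@]2(C)[C@H]1CC=O | intermediate
5 | keto acid: as 4 with 9β-CH2CO2H | O=C1CC[C@H]2[C@](C)(CO[Si](C)(C)C(C)(C)C)CCC[C@]2(C)[C@H]1CC(=O)O | intermediate
6 | N-(acyloxy)phthalimide of 5 | O=C1CC[C@H]2[C@](C)(CO[Si](C)(C)C(C)(C)C)CCC[C@]2(C)[C@H]1CC(=O)ON1C(=O)c2ccccc2C1=O | intermediate
7 | 2,5-dihydroxybenzaldehyde | O=Cc1cc(O)ccc1O | starting material
8 | 3-formyl-4-hydroxyphenyl pivalate | O=Cc1cc(OC(=O)C(C)(C)C)ccc1O | intermediate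
9 | 3-formyl-4-methoxyphenyl pivalate | O=Cc1cc(OC(=O)C(C)(C)C)ccc1OC | intermediate
10 | 3-(hydroxymethyl)-4-methoxyphenol | OCc1cc(O)ccc1OC | intermediate
11 | 2-bromo-5-(hydroxymethyl)-4-methoxyphenol | OCc1cc(O)c(Br)cc1OC | intermediate
12 | bis-TBS ether of 11 | CC(C)(C)[Si](C)(C)OCc1cc(O[Si](C)(C)C(C)(C)C)c(Br)cc1OC | intermediate
13 | arylmagnesium bromide from 12 | CC(C)(C)[Si](C)(C)OCc1cc(O[Si](C)(C)C(C)(C)C)c([Mg]Br)cc1OC | intermediate
14 | arylzinc chloride from 12 | CC(C)(C)[Si](C)(C)OCc1cc(O[Si](C)(C)C(C)(C)C)c([Zn]Cl)cc1OC | intermediate
15 | aryl ketone: C8 ketone, C11 bonded to C1' of the 2-(TBSO)-5-methoxy-4-(TBSOCH2)phenyl ring | O=C1CC[C@H]2[C@](C)(CO[Si](C)(C)C(C)(C)C)CCC[C@]2(C)[C@H]1Cc1cc(OC)c(CO[Si](C)(C)C(C)(C)C)cc1O[Si](C)(C)C(C)(C)C | intermediate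
16 | C7-enol triflate of 15 | FC(F)(F)S(=O)(=O)OC1=CC[C@H]2[C@](C)(CO[Si](C)(C)C(C)(C)C)CCC[C@]2(C)[C@H]1Cc1cc(OC)c(CO[Si](C)(C)C(C)(C)C)cc1O[Si](C)(C)C(C)(C)C | intermediate
17 | drim-7-ene arene, aryl TBS ether | CC1=CC[C@H]2[C@](C)(CO[Si](C)(C)C(C)(C)C)CCC[C@]2(C)[C@H]1Cc1cc(OC)c(CO[Si](C)(C)C(C)(C)C)cc1O[Si](C)(C)C(C)(C)C | intermediate
18 | 2-(drimenylmethyl)-4-methoxy-5-(silyloxymethyl)phenol | CC1=CC[C@H]2[C@](C)(CO[Si](C)(C)C(C)(C)C)CCC[C@]2(C)[C@H]1Cc1cc(OC)c(CO[Si](C)(C)C(C)(C)C)cc1O | intermediate
19 | quinone dimethyl monoketal (C3' dimethyl ketal, C6' ketone) | CC1=CC[C@H]2[C@](C)(CO[Si](C)(C)C(C)(C)C)CCC[C@]2(C)[C@H]1CC1=CC(OC)(OC)C(CO[Si](C)(C)C(C)(C)C)=CC1=O | intermediate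
20 | (R,R)-hydrobenzoin | O[C@H](c1ccccc1)[C@H](O)c1ccccc1 | starting material
21 | quinone monoketal with C3' (R,R)-hydrobenzoin ketal and C6' ketone | CC1=CC[C@H]2[C@](C)(CO[Si](C)(C)C(C)(C)C)CCC[C@]2(C)[C@H]1CC1=CC3(O[C@H](c4ccccc4)[C@@H](c4ccccc4)O3)C(CO[Si](C)(C)C(C)(C)C)=CC1=O | intermediate
22 | C2'-(tert-butylperoxy) C6' enolate | CC1=CC[C@H]2[C@](C)(CO[Si](C)(C)C(C)(C)C)CCC[C@]2(C)[C@H]1CC1=C([O-])C=C(CO[Si](C)(C)C(C)(C)C)C3(O[C@H](c4ccccc4)[C@@H](c4ccccc4)O3)[C@H]1OOC(C)(C)C | intermediate
23 | C1',C2'-epoxy quinone monoketal | CC1=CC[C@H]2[C@](C)(CO[Si](C)(C)C(C)(C)C)CCC[C@]2(C)[C@H]1C[C@@]12O[C@@H]1C3(O[C@H](c4ccccc4)[C@@H](c4ccccc4)O3)C(CO[Si](C)(C)C(C)(C)C)=CC2=O | intermediate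
24 | trans-epoxy carbinol, C3' hydrobenzoin ketal | CC1=CC[C@H]2[C@](C)(CO[Si](C)(C)C(C)(C)C)CCC[C@]2(C)[C@H]1C[C@@]12O[C@@H]1C3(O[C@H](c4ccccc4)[C@@H](c4ccccc4)O3)C(CO[Si](C)(C)C(C)(C)C)=C[C@H]2O | intermediate
25 | bis-TBS ether of epoxypholamin A | CC1=CC[C@H]2[C@](C)(CO[Si](C)(C)C(C)(C)C)CCC[C@]2(C)[C@H]1C[C@@]12O[C@@H]1C(=O)C(CO[Si](C)(C)C(C)(C)C)=C[C@H]2O | intermediate
26 | epoxypholamin A (1'S,2'S,6'R; 4α-CH2OH, 5α-H, 9α-H, 10β-Me) | CC1=CC[C@H]2[C@](C)(CO)CCC[C@]2(C)[C@H]1C[C@@]12O[C@@H]1C(=O)C(CO)=C[C@H]2O | target

## Step count and least certain steps

Total: 19 steps. Longest linear sequence: 14 steps (1 → 26 through steps 1–5 and 11–19; the arene branch 7 → 26 through steps 6–19 is equally long).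

**Step 16 (key step).** The most likely failure is poor discrimination between the two faces of C2', because the phenyl groups are one atom removed from the ring and pseudo-equatorial. A second risk is slow addition at a β carbon hemmed in by the spiro centre, which gives the base time to degrade the dienone. The fallback replaces the covalently bound controller by a catalyst. Setting out from 19, the achiral dimethyl ketal would be epoxidised under asymmetric phase-transfer conditions (t-BuOOH, aq. NaOH, toluene, an N-(9-anthracenylmethyl)cinchonidinium or -cinchoninium chloride, 0 °C). Because the decalin is enantiopure the two possible epoxides are diastereomers, so the better pseudo-enantiomeric catalyst can be chosen and the minor isomer removed by chromatography. This would give the epoxy dimethyl ketal F1. Luche reduction as in step 17 would give the trans carbinol F2, whose dimethyl ketal hydrolyses under the conditions of step 18 far more readily than the dioxolane, returning to the route at 25.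

**Step 11.** The most likely failure is slow capture of the hindered, β-branched C11 radical by nickel. That would allow hydrogen abstraction, dimerisation or a Dowd–Beckwith-type 1,2-acyl shift through the C8 carbonyl, and the ortho-silyloxy arylzinc may also turn over poorly. The fallback forms the same bond by a two-electron path. Setting out from 5, Kochi oxidative decarboxylation (Pb(OAc)4, Cu(OAc)2, pyridine, benzene, 80 °C), in which the C11 radical is oxidised by divalent copper and loses the C9 hydrogen, would give the exocyclic enone F3. Copper-catalysed conjugate addition of 13 (CuBr·SMe2, THF, −40 °C) and protonation of the enolate on work-up, with base equilibration at C9 if needed, places the side chain equatorial and returns at 15.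

**Step 17.** The most likely failure is hydride delivery anti to the oxirane oxygen, which would give the cis epoxy alcohol. The fallback inverts instead of steering. Setting out from 23, the cis carbinol F4 would be accepted as the reduction product (same Luche conditions, or i-Bu2AlH at −78 °C). A Mitsunobu reaction with 4-nitrobenzoic acid (PPh3, diisopropyl azodicarboxylate, toluene, 0 → 25 °C) would invert C6' to the 4-nitrobenzoate F5, and K2CO3/MeOH methanolysis returns at 24.

**Step 18.** The most likely failure is sluggish ionisation of the diphenyl dioxolane, which is deactivated by the adjacent oxirane. Forcing conditions would then open the tertiary C1'–O bond or strip silyl groups unevenly. The fallback reverses the order of unmasking. Setting out from 24, both silyl ethers would be removed first (Et3N·3HF, MeCN, 25 °C) to give the triol ketal F6. The ketal would then be hydrolysed in homogeneous aqueous medium (CF3CO2H/H2O/THF, 0 °C), where the progress of hydrolysis against epoxide opening can be followed, returning at 26.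

## Further compounds

F1 | step 16 | C1',C2'-epoxy quinone dimethyl monoketal | CC1=CC[C@H]2[C@](C)(CO[Si](C)(C)C(C)(C)C)CCC[C@]2(C)[C@H]1C[C@@]12O[C@@H]1C(OC)(OC)C(CO[Si](C)(C)C(C)(C)C)=CC2=O
F2 | step 16 | trans-epoxy carbinol, C3' dimethyl ketal | CC1=CC[C@H]2[C@](C)(CO[Si](C)(C)C(C)(C)C)CCC[C@]2(C)[C@H]1C[C@@]12O[C@@H]1C(OC)(OC)C(CO[Si](C)(C)C(C)(C)C)=C[C@H]2O
F3 | step 11 | exocyclic enone (C9=C11 methylene, C8 ketone, 4α-CH2OTBS) | C=C1C(=O)CC[C@H]2[C@](C)(CO[Si](C)(C)C(C)(C)C)CCC[C@]12C
F4 | step 17 | cis-epoxy carbinol (C6' epimer of 24) | CC1=CC[C@H]2[C@](C)(CO[Si](C)(C)C(C)(C)C)CCC[C@]2(C)[C@H]1C[C@@]12O[C@@H]1C3(O[C@H](c4ccccc4)[C@@H](c4ccccc4)O3)C(CO[Si](C)(C)C(C)(C)C)=C[C@@H]2O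
F5 | step 17 | 4-nitrobenzoate of 24 | CC1=CC[C@H]2[C@](C)(CO[Si](C)(C)C(C)(C)C)CCC[C@]2(C)[C@H]1C[C@@]12O[C@@H]1C3(O[C@H](c4ccccc4)[C@@H](c4ccccc4)O3)C(CO[Si](C)(C)C(C)(C)C)=C[C@H]2OC(=O)c1ccc([N+](=O)[O-])cc1
F6 | step 18 | triol with C3' hydrobenzoin ketal | CC1=CC[C@H]2[C@](C)(CO)CCC[C@]2(C)[C@H]1C[C@@]12O[C@@H]1C3(O[C@H](c4ccccc4)[C@@H](c4ccccc4)O3)C(CO)=C[C@H]2O
A1 | alternative 1 | 2-(drimenylmethyl)-5-(silyloxymethyl)cyclohexa-1,3-diene | CC1=CC[C@H]2[C@](C)(CO[Si](C)(C)C(C)(C)C)CCC[C@]2(C)[C@H]1CC1=CC[C@@H](CO[Si](C)(C)C(C)(C)C)C=C1
A2 | alternative 1 | 2,3-dioxabicyclo[2.2.2]octene endoperoxide | CC1=CC[C@H]2[C@](C)(CO[Si](C)(C)C(C)(C)C)CCC[C@]2(C)[C@H]1CC1=C[C@H]2OO[C@@H]1C[C@H]2CO[Si](C)(C)C(C)(C)C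
A3 | alternative 1 | 4-hydroxycyclohex-2-enone (C3' ketone, C6' carbinol, sp3 C4') | CC1=CC[C@H]2[C@](C)(CO[Si](C)(C)C(C)(C)C)CCC[C@]2(C)[C@H]1CC1=CC(=O)[C@H](CO[Si](C)(C)C(C)(C)C)C[C@H]1O
A4 | alternative 2 | acyclic epoxy dienone | CC1=CC[C@H]2[C@](C)(CO[Si](C)(C)C(C)(C)C)CCC[C@]2(C)[C@H]1C[C@]1(O[C@@H]1C(=O)C(=C)CO[Si](C)(C)C(C)(C)C)[C@H](O[Si](C)(C)C(C)(C)C)C=C
A5 | alternative 2 | tris-silyl ether of the target | CC1=CC[C@H]2[C@](C)(CO[Si](C)(C)C(C)(C)C)CCC[C@]2(C)[C@H]1C[C@@]12O[C@@H]1C(=O)C(CO[Si](C)(C)C(C)(C)C)=C[C@H]2O[Si](C)(C)C(C)(C)C
A6 | alternative 3 | terminal alkyne on C11 | CC1=CC[C@H]2[C@](C)(CO[Si](C)(C)C(C)(C)C)CCC[C@]2(C)[C@H]1CC#C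
A7 | alternative 3 | pentacarbonyl[methoxy(3-silyloxyprop-1-en-2-yl)carbene]chromium, (OC)5Cr=C(OMe)C(=CH2)CH2OTBS | COC(=[Cr](=C=O)(=C=O)(=C=O)(=C=O)=C=O)C(=C)CO[Si](C)(C)C(C)(C)C
A8 | alternative 3 | 2-(drimenylmethyl)-4-methoxy-5-(silyloxymethyl)phenol (same as 18) | CC1=CC[C@H]2[C@](C)(CO[Si](C)(C)C(C)(C)C)CCC[C@]2(C)[C@H]1Cc1cc(OC)c(CO[Si](C)(C)C(C)(C)C)cc1O
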